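**Assumption:** the SMILES descriptor corresponds to (R) at C‑2 (O > CH2Ar > CH2‑alkyl > H); the E/Z mixture from step 6 is carried on together, since both isomers give the same product on hydrogenation.

**Retrosynthetic overview**
- Target ⇒ global hydrogenation (alkene saturation and O‑debenzylation) of a dibenzyl‑protected tridec‑4‑enyl acetate; the acetate is installed while the phenols are still benzylated.
- C4=C5 ⇒ cross‑metathesis of the homoallylic acetate with dec‑1‑ene.
- Key C2–C3 bond and the C2 stereocentre ⇒ Brown asymmetric allylboration of [3,5‑bis(benzyloxy)phenyl]acetaldehyde with (+)‑Ipc2B(allyl).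
- Aldehyde ⇒ methyl 3,5‑dihydroxyphenylacetate by benzylation, LiAlH4 reduction and Dess–Martin oxidation.
- No ring is formed; the benzene ring is bought with the starting ester.

**Step 1**
Reactants: 1 methyl 2-(3,5-dihydroxyphenyl)acetate
Product: 2 methyl 2-[3,5-bis(benzyloxy)phenyl]acetate
Conditions: BnBr (2.4 equiv), K2CO3 (3 equiv), acetone, reflux
Reagents that add atoms: benzyl bromide, BrCc1ccccc1
Why: Williamson ether synthesis, in which the phenoxides are alkylated by the SN2‑active benzyl bromide far faster than the ester α‑carbon under K2CO3, and benzyl is chosen because it is removed by the final hydrogenation.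

**Step 2**
Reactants: 2 methyl 2-[3,5-bis(benzyloxy)phenyl]acetate
Product: 3 2-[3,5-bis(benzyloxy)phenyl]ethan-1-ol
Conditions: LiAlH4, THF, 0 °C → rt; Fieser work-up
Reagents that add atoms: none
Why: Hydride reduction of the ester with LiAlH4 goes cleanly to the primary alcohol and leaves the aryl benzyl ethers untouched.

**Step 3**
Reactants: 3 2-[3,5-bis(benzyloxy)phenyl]ethan-1-ol
Product: 4 2-[3,5-bis(benzyloxy)phenyl]acetaldehyde
Conditions: Dess–Martin periodinane (1.2 equiv), CH2Cl2, 0 °C → rt; aq. Na2S2O3/NaHCO3 wash; crude aldehyde used at once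
Reagents that add atoms: none
Why: Dess–Martin oxidation is near‑neutral and non‑enolising, so the primary alcohol stops at the sensitive arylacetaldehyde without over‑oxidation or aldol self‑condensation.

**Step 4**
Reactants: 4 2-[3,5-bis(benzyloxy)phenyl]acetaldehyde; 5 (+)-B-allyldiisopinocampheylborane [(+)-Ipc2B(allyl), Ipc groups from (1S,5S)-(−)-α-pinene]
Product: 7 (R)-1-[3,5-bis(benzyloxy)phenyl]pent-4-en-2-ol, via borinate ester 6 (not isolated)
Conditions: 5 (1.3 equiv, titrated 1 M pentane solution), Et2O, −78 °C; then 3 M NaOH, 30% H2O2, 0 °C → rt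
Reagents that add atoms: none
Why: Brown asymmetric allylboration (carbonyl allylation) transfers the allyl group through a closed six‑membered chair transition state whose facial bias is fixed by the isopinocampheyl groups; the (+)-reagent adds in the same sense as in its known conversion of benzaldehyde into (R)-1-phenylbut-3-en-1-ol, which here (ArCH2 > allyl in CIP rank) is the 2R alcohol, and alkaline peroxide then cleaves the borinate.

**Step 5**
Reactants: 7 (R)-1-[3,5-bis(benzyloxy)phenyl]pent-4-en-2-ol
Product: 8 (R)-1-[3,5-bis(benzyloxy)phenyl]pent-4-en-2-yl acetate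
Conditions: Ac2O, pyridine, DMAP (cat.), CH2Cl2, 0 °C → rt
Reagents that add atoms: acetic anhydride, CC(=O)OC(C)=O
Why: DMAP‑catalysed acylation esterifies the only free hydroxyl with retention at C2, and doing it while the phenols are benzylated guarantees that only the secondary alcohol carries the acetate.

**Step 6**
Reactants: 8 (R)-1-[3,5-bis(benzyloxy)phenyl]pent-4-en-2-yl acetate; 9 dec-1-ene
Product: 10 (2R,4E)-1-[3,5-bis(benzyloxy)phenyl]tridec-4-en-2-yl acetate (E major, some Z)
Conditions: 9 (4 equiv), Grubbs 2nd-generation catalyst (5 mol%), CH2Cl2, 40 °C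
Reagents that add atoms: none
Why: Olefin cross‑metathesis between two unhindered terminal alkenes is driven by loss of ethene and pushed to the cross product by excess dec‑1‑ene, and the alkene geometry is irrelevant because it is hydrogenated next.

**Step 7**
Reactants: 10 (2R,4E)-1-[3,5-bis(benzyloxy)phenyl]tridec-4-en-2-yl acetate
Product: 11 (R)-1-(3,5-dihydroxyphenyl)tridecan-2-yl acetate
Conditions: H2 (1 atm), 10% Pd/C, EtOAc, rt
Reagents that add atoms: none
Why: Heterogeneous catalytic hydrogenation saturates the disubstituted alkene and hydrogenolyses both aryl benzyl ethers in one operation, while the non‑benzylic, non‑allylic secondary acetate and the C2 stereocentre are not touched.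

**Compound list**
1 | methyl 2-(3,5-dihydroxyphenyl)acetate | COC(=O)Cc1cc(O)cc(O)c1 | starting material
2 | methyl 2-[3,5-bis(benzyloxy)phenyl]acetate | COC(=O)Cc1cc(OCc2ccccc2)cc(OCc2ccccc2)c1 | intermediate
3 | 2-[3,5-bis(benzyloxy)phenyl]ethan-1-ol | OCCc1cc(OCc2ccccc2)cc(OCc2ccccc2)c1 | intermediate
4 | 2-[3,5-bis(benzyloxy)phenyl]acetaldehyde | O=CCc1cc(OCc2ccccc2)cc(OCc2ccccc2)c1 | intermediate
5 | (+)-B-allyldiisopinocampheylborane (Ipc groups from (−)-α-pinene; they give (1S,2S,3S,5R)-isopinocampheol on oxidation) | C=CCB([C@H]1C[C@H]2C[C@@H]([C@@H]1C)C2(C)C)[C@H]1C[C@H]2C[C@@H]([C@@H]1C)C2(C)C | starting material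
6 | (R)-1-[3,5-bis(benzyloxy)phenyl]pent-4-en-2-yl diisopinocampheylborinate | C=CC[C@H](Cc1cc(OCc2ccccc2)cc(OCc2ccccc2)c1)OB([C@H]1C[C@H]2C[C@@H]([C@@H]1C)C2(C)C)[C@H]1C[C@H]2C[C@@H]([C@@H]1C)C2(C)C | intermediate
7 | (R)-1-[3,5-bis(benzyloxy)phenyl]pent-4-en-2-ol | C=CC[C@H](Cc1cc(OCc2ccccc2)cc(OCc2ccccc2)c1)O | intermediate
8 | (R)-1-[3,5-bis(benzyloxy)phenyl]pent-4-en-2-yl acetate | C=CC[C@H](Cc1cc(OCc2ccccc2)cc(OCc2ccccc2)c1)OC(C)=O | intermediate
9 | dec-1-ene | C=CCCCCCCCC | starting material
10 | (2R,4E)-1-[3,5-bis(benzyloxy)phenyl]tridec-4-en-2-yl acetate | CCCCCCCC/C=C/C[C@H](Cc1cc(OCc2ccccc2)cc(OCc2ccccc2)c1)OC(C)=O | intermediate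
11 | (R)-1-(3,5-dihydroxyphenyl)tridecan-2-yl acetate | CCCCCCCCCCC[C@H](Cc1cc(O)cc(O)c1)OC(C)=O | target

**Total step count:** 7. **Longest linear sequence:** 7 steps (1 → 11).

**Three steps most likely to fail**

Step 4 (yield and ee of the allylboration depend on the enolisable, aldol‑prone aldehyde 4). The fallback sets out from alcohol 3 and never isolates the aldehyde. Alcohol 3 is heated with allyl acetate, [Ir(cod)Cl]2, a BINAP‑type ligand, 4‑chloro‑3‑nitrobenzoic acid and Cs2CO3 in THF at 100 °C (iridium‑catalysed transfer‑hydrogenative carbonyl allylation). The catalyst dehydrogenates 3 to aldehyde 4 only transiently and allylates it from a chiral π‑allyl iridium complex, and the route is rejoined at 7. I expect the (R)‑ligand to give the 2R alcohol, but I am not certain of the sense, so the ligand antipode is fixed on small scale by chiral HPLC against 7 from step 4. This fallback makes no new compound (F0).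

Step 6 (statistical cross‑metathesis: homodimer of 8, alkene migration, ruthenium residues). The fallback sets out from 8 and builds the chain by sp3–sp3 coupling instead. Hydroboration of the terminal alkene with 9‑BBN in THF gives (R)-1-[3,5-bis(benzyloxy)phenyl]-5-(9-borabicyclo[3.3.1]nonan-9-yl)pentan-2-yl acetate F1, used in the same flask. B‑alkyl Suzuki–Miyaura coupling with 1‑bromooctane (Pd(OAc)2, PCy3, K3PO4·H2O, THF, rt) gives the saturated (R)-1-[3,5-bis(benzyloxy)phenyl]tridecan-2-yl acetate F2. Hydrogenolysis of F2 (H2, Pd/C, EtOAc) comes back to the route at 11.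

Step 7 (Pd may migrate the double bond toward C3 and hydrogenolyse the then‑allylic acetate, or debenzylation may stall on poisoned catalyst). The fallback sets out from 10 and avoids Pd entirely. BCl3 with pentamethylbenzene as cation scavenger in CH2Cl2 at −78 °C removes both benzyl ethers and gives (2R,4E)-1-(3,5-dihydroxyphenyl)tridec-4-en-2-yl acetate F3. Diimide reduction of F3 (2‑nitrobenzenesulfonyl hydrazide, Et3N, CH2Cl2, rt) saturates the alkene and comes back to the route at 11.

**Further compounds**
F0 | step 4 | none | none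
F1 | step 6 | (R)-1-[3,5-bis(benzyloxy)phenyl]-5-(9-borabicyclo[3.3.1]nonan-9-yl)pentan-2-yl acetate | C(CCB1C2CCCC1CCC2)[C@H](Cc1cc(OCc2ccccc2)cc(OCc2ccccc2)c1)OC(C)=O
F2 | step 6 | (R)-1-[3,5-bis(benzyloxy)phenyl]tridecan-2-yl acetate | CCCCCCCCCCC[C@H](Cc1cc(OCc2ccccc2)cc(OCc2ccccc2)c1)OC(C)=O
F3 | step 7 | (2R,4E)-1-(3,5-dihydroxyphenyl)tridec-4-en-2-yl acetate | CCCCCCCC/C=C/C[C@H](Cc1cc(O)cc(O)c1)OC(C)=O
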